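**Overview**

- Retrosynthetic cuts, in order: the heptenyl C=C (cross-metathesis with 1-heptene); the ring alkene C1=C2, with the C2 methylene handed over to the alkyne terminus (ring-closing enyne metathesis); C2–C3 (2-lithioallyl alkoxide + epoxy aldehyde); C6–C1 (acetylide + Weinreb amide); C4=C5, later the oxirane (Z-selective phosphonate olefination); C5–CH2 of the side chain (phosphonate alkylation with a 4-bromotiglate).
- Forward: the open chain is joined in the order tiglate side chain → phosphonate → Z-enoate → ynone → oxirane → hydroxymethylvinyl unit; the only carbocycle, the cyclohexene of the 7-oxabicyclo[4.1.0]heptene, is closed after all four stereocentres are in place; the pentyl terminus then comes by cross-metathesis and two protecting groups are removed.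
- Feature that permits the key step: the tetrasubstituted ring alkene C1=C2 conjugated to the exocyclic alkene on C1 is a 1-alkenylcyclohexene, the product pattern of a 1,7-enyne metathesis, and the cis-fused C4–C5 oxirane ring locks C3 and C6 on the same side so that the alkyne on C6 and the alkene on C3 are held within reach.
- Stereochemistry: C6 from a CBS reduction of the ynone; C4 and C5 from C6 by hydroxyl-directed threo epoxidation of the Z-alkene; C3 from the oxirane by Felkin–Anh addition; Z-alkene (later cis-oxirane) from the Still–Gennari step; side-chain E-alkene from tiglic acid; heptenyl E-alkene from cross-metathesis.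

Key step: step 14

Remark: atoms are numbered as in the final ring (C1 heptenyl-bearing and C2 hydroxymethyl-bearing alkene carbons, C3 carbinol, C4 and quaternary C5 oxirane carbons, C6 carbinol); in step 7 the branched alkenyl group is assumed to act as the large ketone substituent toward the oxazaborolidine.

**Route**

Step 1
Reactants: 1 tiglic acid
Product: 2 tert-butyl tiglate
Conditions: isobutylene, H2SO4 (cat.), CH2Cl2, sealed vessel, rt
Reagents that add atoms: isobutylene (2-methylpropene), C=C(C)C
Why: Acid-catalysed esterification by addition of the carboxylic acid to isobutylene (tert-butyl cation capture) gives the hindered ester that later resists amide formation and organolithium reagents, without touching the E-alkene.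

Step 2
Reactants: 2 tert-butyl tiglate
Product: 3 tert-butyl (E)-4-bromo-2-methylbut-2-enoate
Conditions: NBS, AIBN (cat.), PhCF3, reflux
Reagents that add atoms: N-bromosuccinimide, O=C1CCC(=O)N1Br
Why: Wohl–Ziegler radical bromination, in which hydrogen abstraction from the C4 methyl gives an allyl radical delocalised onto the ester-bearing carbon, so bromine should enter mainly at C4 (the minor 2-bromomethyl isomer being removed by chromatography) with the more stable E geometry kept.

Step 3
Reactants: 3 tert-butyl (E)-4-bromo-2-methylbut-2-enoate + 4 methyl bis(2,2,2-trifluoroethyl)phosphonoacetate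
Product: 5 alpha-alkylated phosphonate diester (racemic at the phosphonate carbon)
Conditions: 4 (excess), NaH, THF/DMF, 0 °C; then 3, 0 °C → rt
Reagents that add atoms: none
Why: C-alkylation of the sodium phosphonoacetate anion by SN2 displacement at the primary allylic bromide (the SN2' position is a fully substituted alkene carbon), excess 4 holding back double alkylation; the new stereocentre is racemic and is destroyed in the next step.

Step 4
Reactants: 5 alpha-alkylated phosphonate diester + 6 (tert-butyldimethylsilyloxy)acetaldehyde
Product: 7 Z-trisubstituted enoate diester (methyl ester cis to CH2OSi)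
Conditions: KN(SiMe3)2, 18-crown-6, THF, −78 °C; then 6
Reagents that add atoms: none
Why: Still–Gennari olefination, in which the electron-poor trifluoroethyl phosphonate eliminates fast and irreversibly from the kinetically formed adduct under dissociating conditions, placing the aldehyde residue cis to the ester and so setting the Z-alkene that becomes the cis-oxirane.

Step 5
Reactants: 7 Z-trisubstituted enoate diester
Product: 8 Z-configured Weinreb amide
Conditions: MeNH(OMe)·HCl, i-PrMgCl, THF, −20 → 0 °C
Reagents that add atoms: N,O-dimethylhydroxylamine hydrochloride, CNOC.Cl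
Why: Weinreb amide formation by acyl substitution of the methyl ester with the chloromagnesium amide made in the flask; the tert-butyl ester is too hindered to react and the Z geometry is not affected.

Step 6
Reactants: 8 Z-configured Weinreb amide + 9 trimethylsilylacetylene
Product: 11 cross-conjugated Z-enynone, via lithium (trimethylsilyl)acetylide 10 (not isolated)
Conditions: 9, n-BuLi, THF, −78 °C; then 8, −78 → −20 °C; aq. NH4Cl
Reagents that add atoms: none
Why: Weinreb ketone synthesis, in which the lithium acetylide adds once and the chelated tetrahedral adduct collapses to the ynone only on work-up, forming the C6–C1 bond while the tert-butyl ester is inert at low temperature.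

Step 7
Reactants: 11 cross-conjugated Z-enynone
Product: 12 (6S)-propargylic allylic alcohol
Conditions: (S)-Me-CBS oxazaborolidine [(S)-1-methyl-3,3-diphenyltetrahydro-1H,3H-pyrrolo[1,2-c][1,3,2]oxazaborole] (20 mol %), catecholborane, toluene, −78 °C; then MeOH, pH 10 buffer wash
Reagents that add atoms: none
Why: Corey–Bakshi–Shibata reduction, in which the ketone binds to the ring boron of the (S)-oxazaborolidine with the branched Z-alkenyl group as the large substituent and the slim silylalkynyl group as the small one, so hydride is delivered to the face that gives the (S)-carbinol at C6 (the sense of (R)-1-phenylethanol from acetophenone).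

Step 8
Reactants: 12 (6S)-propargylic allylic alcohol
Product: 13 threo epoxy alcohol (4R,5S,6R)
Conditions: mCPBA, NaHCO3, CH2Cl2, 0 °C
Reagents that add atoms: 3-chloroperoxybenzoic acid, OOC(=O)c1cccc(Cl)c1
Why: Hydroxyl-directed (Henbest-type) peracid epoxidation, in which the C6–H eclipses the alkene to avoid A(1,3) strain with the cis CH2OSi group, so oxygen is delivered syn to the C6 hydroxyl of that conformer and gives the threo epoxy alcohol (C4 and C5 set from C6, the Z geometry becoming the cis-oxirane), while the electron-poor enoate and the silylalkyne do not react.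

Step 9
Reactants: 13 threo epoxy alcohol
Product: 14 bis-silyl ether (4R,5R,6R)
Conditions: t-BuMe2SiOTf, 2,6-lutidine, CH2Cl2, −78 °C
Reagents that add atoms: tert-butyldimethylsilyl triflate, CC(C)(C)[Si](C)(C)OS(=O)(=O)C(F)(F)F
Why: Silylation of the hindered secondary alcohol with the silyl triflate and a non-nucleophilic base protects C6–OH without change at any stereocentre, and tert-butyl ester and oxirane survive the brief cold exposure.

Step 10
Reactants: 14 bis-silyl ether
Product: 15 primary epoxy alcohol with C6 silyl ether (4R,5R,6R)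
Conditions: HF·pyridine, pyridine, THF, 0 °C
Reagents that add atoms: none
Why: Selective desilylation, in which pyridine-buffered HF cleaves the unhindered primary silyl ether much faster than the neopentyl-like propargylic secondary one and leaves oxirane, alkynylsilane and tert-butyl ester intact.

Step 11
Reactants: 15 primary epoxy alcohol with C6 silyl ether
Product: 16 cis-epoxy aldehyde (4S,5R,6R)
Conditions: Dess–Martin periodinane, NaHCO3, CH2Cl2, 0 °C → rt
Reagents that add atoms: none
Why: Dess–Martin oxidation under bicarbonate buffer stops at the aldehyde and is mild enough that the oxirane-bearing alpha carbon C4 does not epimerise.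

Step 12
Reactants: 16 cis-epoxy aldehyde + 17 2-bromoallyl alcohol
Product: 19 (3R)-epoxy enyne diol bearing the C-silylated alkyne, via 2-lithioallyl lithium alkoxide 18 (not isolated)
Conditions: 17, t-BuLi (3 equiv.), Et2O, −78 → 0 °C; then 16, −78 °C; aq. NH4Cl
Reagents that add atoms: none
Why: Bromine–lithium exchange and O-deprotonation give the 2-lithioallyl alkoxide, which adds under Felkin–Anh control (the C4–O bond of the oxirane anti to the incoming vinyl carbanion, which passes the small C4 hydrogen), so the C2–C3 bond forms with the 3R configuration, cis to the oxirane oxygen in the later ring; ester, oxirane and alkynylsilane are inert at −78 °C.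

Step 13
Reactants: 19 (3R)-epoxy enyne diol bearing the C-silylated alkyne
Product: 20 acyclic epoxy 1,7-enyne with terminal alkyne (3R,4R,5R,6R)
Conditions: K2CO3 (cat.), MeOH, 0 °C
Reagents that add atoms: none
Why: Base-catalysed methanolysis of the alkynyl C–Si bond (protodesilylation through a pentacoordinate silicate) frees the terminal alkyne, the O-silyl ether, tert-butyl ester and oxirane being stable to catalytic carbonate in the cold.

Step 14
Reactants: 20 acyclic epoxy 1,7-enyne with terminal alkyne
Product: 21 1-vinyl epoxycyclohexene diene (3R,4R,5R,6R)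
Conditions: RuCl2(=CH-C6H4-2-O-i-Pr)[1,3-bis(2-methylphenyl)imidazolidin-2-ylidene] (10 mol %), ethylene (1 atm), toluene (0.005 M), 60 °C
Reagents that add atoms: none
Why: The ruthenium methylidene formed under ethylene adds to the terminal alkyne with its carbon on the alkyne terminus, so a vinylcarbene stands on C1; this carbene undergoes intramolecular [2+2] cycloaddition and cycloreversion with the CH2=C2 alkene, which forms the C1=C2 ring bond, leaves the former C2 methylene on the alkyne terminus as the exocyclic vinyl group and regenerates the methylidene. The closest known reaction type is the ruthenium-catalysed ring-closing metathesis of 1,7-enynes to 1-vinylcyclohexenes, including the less common cases in which a 1,1-disubstituted alkene closes to a tetrasubstituted ring alkene. The six-membered carbocycle closes in the exo mode, only the inner alkyne carbon C1 becoming a ring atom. No stereocentre is formed and none of the four existing ones (C3 to C6) is touched. The step needs initiation at the alkyne and six-ring exo closure in preference to seven-ring endo closure, ethylene interception or oligomerisation; the terminal alkyne is the only site that reacts fast with the methylidene (the electron-poor trisubstituted enoate and the oxirane are inert), and the cis-oxirane acts as a Z-alkene-like tether that holds C3 and C6 syn and the two termini close, helped by high dilution and the free allylic C3 hydroxyl. The catalyst with the small o-tolyl N-heterocyclic carbene is chosen because the ruthenacyclobutane on the way to the tetrasubstituted alkene is crowded.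

Step 15
Reactants: 21 1-vinyl epoxycyclohexene diene + 22 1-heptene
Product: 23 protected target with E-heptenyl chain (3R,4R,5R,6R)
Conditions: 22 (excess), second-generation Hoveyda–Grubbs catalyst RuCl2(=CH-C6H4-2-O-i-Pr)(H2IMes) (5 mol %), CH2Cl2, 40 °C
Reagents that add atoms: none
Why: Olefin cross-metathesis, in which only the monosubstituted terminal vinyl of the diene can form a ruthenium alkylidene (the tetrasubstituted ring alkene and the trisubstituted enoate are inert) and reversible exchange with excess 1-heptene under ethylene loss gives the thermodynamically preferred conjugated E-alkene.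

Step 16
Reactants: 23 protected target with E-heptenyl chain
Product: 25 C6-O-silylated carboxylic acid, via tris(trimethylsilyl) intermediate 24 (not isolated)
Conditions: Me3SiOTf, 2,6-lutidine, CH2Cl2, −20 → 0 °C; then MeOH, 0 °C → rt
Reagents that add atoms: none
Why: Silyl triflate-mediated tert-butyl ester cleavage, in which O-silylation of the ester carbonyl is followed by loss of the tert-butyl cation as isobutene to give the silyl ester (the two free hydroxyls are silylated in passing) and methanol then removes all three trimethylsilyl groups; the lutidine buffer and low temperature should spare the oxirane (deactivated by its two oxygen-bearing neighbours), the diene and the C6 silyl ether.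

Step 17
Reactants: 25 C6-O-silylated carboxylic acid
Product: 26 target CNP0087193.3
Conditions: Bu4NF, AcOH, THF, 0 °C → rt
Reagents that add atoms: none
Why: Fluoride-induced cleavage of the last silyl ether, with acetic acid keeping the C6 oxygen protonated, which shuts off Payne-type epoxide migration and leaves the diene, the oxirane and all four stereocentres untouched.

**Compound list**

1 | tiglic acid, (E)-2-methylbut-2-enoic acid | C/C=C(\C)C(=O)O | starting material
2 | tert-butyl tiglate, tert-butyl (E)-2-methylbut-2-enoate | C/C=C(\C)C(=O)OC(C)(C)C | intermediate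
3 | tert-butyl (E)-4-bromo-2-methylbut-2-enoate | BrC/C=C(\C)C(=O)OC(C)(C)C | intermediate
4 | methyl bis(2,2,2-trifluoroethyl)phosphonoacetate | COC(=O)CP(=O)(OCC(F)(F)F)OCC(F)(F)F | starting material
5 | 6-tert-butyl 1-methyl (E)-2-[bis(2,2,2-trifluoroethoxy)phosphoryl]-5-methylhex-4-enedioate (racemic at C2) | COC(=O)C(C/C=C(\C)C(=O)OC(C)(C)C)P(=O)(OCC(F)(F)F)OCC(F)(F)F | intermediate
6 | (tert-butyldimethylsilyloxy)acetaldehyde | CC(C)(C)[Si](C)(C)OCC=O | starting material
7 | 6-tert-butyl 1-methyl (E)-2-[(Z)-2-(tert-butyldimethylsilyloxy)ethylidene]-5-methylhex-4-enedioate (methyl ester cis to CH2OSi) | CC(C)(C)[Si](C)(C)OC/C=C(\C(=O)OC)C/C=C(\C)C(=O)OC(C)(C)C | intermediate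
8 | tert-butyl (2E,5Z)-7-(tert-butyldimethylsilyloxy)-5-[methoxy(methyl)carbamoyl]-2-methylhepta-2,5-dienoate | CC(C)(C)[Si](C)(C)OC/C=C(\C(=O)N(C)OC)C/C=C(\C)C(=O)OC(C)(C)C | intermediate
9 | trimethylsilylacetylene | C#C[Si](C)(C)C | starting material
10 | lithium (trimethylsilyl)acetylide | [Li]C#C[Si](C)(C)C | intermediate (not isolated)
11 | tert-butyl (2E,5Z)-7-(tert-butyldimethylsilyloxy)-2-methyl-5-[3-(trimethylsilyl)prop-2-ynoyl]hepta-2,5-dienoate | CC(C)(C)[Si](C)(C)OC/C=C(\C(=O)C#C[Si](C)(C)C)C/C=C(\C)C(=O)OC(C)(C)C | intermediate
12 | tert-butyl (2E,5Z)-7-(tert-butyldimethylsilyloxy)-5-[(1S)-1-hydroxy-3-(trimethylsilyl)prop-2-yn-1-yl]-2-methylhepta-2,5-dienoate | CC(C)(C)[Si](C)(C)OC/C=C(\[C@@H](C#C[Si](C)(C)C)O)C/C=C(\C)C(=O)OC(C)(C)C | intermediate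
13 | tert-butyl (E)-4-[(2S,3R)-3-[(tert-butyldimethylsilyloxy)methyl]-2-[(1R)-1-hydroxy-3-(trimethylsilyl)prop-2-yn-1-yl]oxiran-2-yl]-2-methylbut-2-enoate (threo epoxy alcohol) | CC(C)(C)[Si](C)(C)OC[C@H]1O[C@@]1(C/C=C(\C)C(=O)OC(C)(C)C)[C@@H](C#C[Si](C)(C)C)O | intermediate
14 | tert-butyl (E)-4-[(2R,3R)-3-[(tert-butyldimethylsilyloxy)methyl]-2-[(1R)-1-(tert-butyldimethylsilyloxy)-3-(trimethylsilyl)prop-2-yn-1-yl]oxiran-2-yl]-2-methylbut-2-enoate | CC(C)(C)[Si](C)(C)OC[C@H]1O[C@@]1(C/C=C(\C)C(=O)OC(C)(C)C)[C@@H](C#C[Si](C)(C)C)O[Si](C)(C)C(C)(C)C | intermediate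
15 | tert-butyl (E)-4-[(2R,3R)-2-[(1R)-1-(tert-butyldimethylsilyloxy)-3-(trimethylsilyl)prop-2-yn-1-yl]-3-(hydroxymethyl)oxiran-2-yl]-2-methylbut-2-enoate | OC[C@H]1O[C@@]1(C/C=C(\C)C(=O)OC(C)(C)C)[C@@H](C#C[Si](C)(C)C)O[Si](C)(C)C(C)(C)C | intermediate
16 | tert-butyl (E)-4-[(2R,3S)-2-[(1R)-1-(tert-butyldimethylsilyloxy)-3-(trimethylsilyl)prop-2-yn-1-yl]-3-formyloxiran-2-yl]-2-methylbut-2-enoate (cis-epoxy aldehyde) | O=C[C@H]1O[C@@]1(C/C=C(\C)C(=O)OC(C)(C)C)[C@@H](C#C[Si](C)(C)C)O[Si](C)(C)C(C)(C)C | intermediate
17 | 2-bromoallyl alcohol, 2-bromoprop-2-en-1-ol | OCC(Br)=C | starting material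
18 | 2-lithioallyl lithium alkoxide (C,O-dilithio reagent) | [Li]OCC([Li])=C | intermediate (not isolated)
19 | tert-butyl (E)-4-[(2R,3R)-2-[(1R)-1-(tert-butyldimethylsilyloxy)-3-(trimethylsilyl)prop-2-yn-1-yl]-3-[(1R)-1-hydroxy-2-(hydroxymethyl)prop-2-en-1-yl]oxiran-2-yl]-2-methylbut-2-enoate | C=C(CO)[C@@H](O)[C@H]1O[C@@]1(C/C=C(\C)C(=O)OC(C)(C)C)[C@@H](C#C[Si](C)(C)C)O[Si](C)(C)C(C)(C)C | intermediate
20 | tert-butyl (E)-4-[(2R,3R)-2-[(1R)-1-(tert-butyldimethylsilyloxy)prop-2-yn-1-yl]-3-[(1R)-1-hydroxy-2-(hydroxymethyl)prop-2-en-1-yl]oxiran-2-yl]-2-methylbut-2-enoate (epoxy 1,7-enyne) | C=C(CO)[C@@H](O)[C@H]1O[C@@]1(C/C=C(\C)C(=O)OC(C)(C)C)[C@@H](C#C)O[Si](C)(C)C(C)(C)C | intermediate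
21 | tert-butyl (E)-4-[(1R,2R,5R,6R)-2-(tert-butyldimethylsilyloxy)-3-ethenyl-5-hydroxy-4-(hydroxymethyl)-7-oxabicyclo[4.1.0]hept-3-en-1-yl]-2-methylbut-2-enoate | C=CC1=C(CO)[C@@H](O)[C@H]2O[C@@]2(C/C=C(\C)C(=O)OC(C)(C)C)[C@@H]1O[Si](C)(C)C(C)(C)C | intermediate
22 | 1-heptene | C=CCCCCC | starting material
23 | tert-butyl (E)-4-[(1R,2R,5R,6R)-2-(tert-butyldimethylsilyloxy)-3-[(E)-hept-1-en-1-yl]-5-hydroxy-4-(hydroxymethyl)-7-oxabicyclo[4.1.0]hept-3-en-1-yl]-2-methylbut-2-enoate | CCCCC/C=C/C1=C(CO)[C@@H](O)[C@H]2O[C@@]2(C/C=C(\C)C(=O)OC(C)(C)C)[C@@H]1O[Si](C)(C)C(C)(C)C | intermediate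
24 | trimethylsilyl ester of 25 with both free hydroxyls as trimethylsilyl ethers (tris(trimethylsilyl) intermediate) | CCCCC/C=C/C1=C(CO[Si](C)(C)C)[C@@H](O[Si](C)(C)C)[C@H]2O[C@@]2(C/C=C(\C)C(=O)O[Si](C)(C)C)[C@@H]1O[Si](C)(C)C(C)(C)C | intermediate (not isolated)
25 | (E)-4-[(1R,2R,5R,6R)-2-(tert-butyldimethylsilyloxy)-3-[(E)-hept-1-en-1-yl]-5-hydroxy-4-(hydroxymethyl)-7-oxabicyclo[4.1.0]hept-3-en-1-yl]-2-methylbut-2-enoic acid | CCCCC/C=C/C1=C(CO)[C@@H](O)[C@H]2O[C@@]2(C/C=C(\C)C(=O)O)[C@@H]1O[Si](C)(C)C(C)(C)C | intermediate
26 | (E)-4-[(1S,2R,5R,6R)-3-[(E)-hept-1-en-1-yl]-2,5-dihydroxy-4-(hydroxymethyl)-7-oxabicyclo[4.1.0]hept-3-en-1-yl]-2-methylbut-2-enoic acid (CNP0087193.3) | CCCCC/C=C/C1=C(CO)[C@@H](O)[C@H]2O[C@@]2(C/C=C(\C)C(=O)O)[C@@H]1O | target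

**Step count**

Total: 17 steps. Longest linear sequence: 17 steps from tiglic acid 1; all other building blocks (4, 6, 9, 17, 22) are bought.

**Steps most likely to fail**

1. Step 14 (ring-closing enyne metathesis). The vinylcarbene on C1 may be intercepted by ethylene or by a second alkyne faster than it closes onto the crowded 1,1-disubstituted alkene, or the methylidene may add to the alkyne with the opposite regiochemistry and lead to seven-ring endo closure. The fallback is a relay metathesis that inverts the order of events (ene first, then yne); it sets out from aldehyde 16 and returns at diene 21. 5-Hexenal is condensed with triethyl 2-bromo-2-phosphonoacetate (NaH, THF, Horner–Wadsworth–Emmons) to ethyl (Z)-2-bromoocta-2,7-dienoate F1, which i-Bu2AlH reduces to (Z)-2-bromoocta-2,7-dien-1-ol F2. Its dilithio derivative (t-BuLi, Et2O) adds to 16 as in step 12 to give the relay epoxy diol F3, and K2CO3/MeOH frees the alkyne to give the relay enyne F4. Second-generation Grubbs catalyst RuCl2(=CHPh)(H2IMes)(PCy3) in CH2Cl2 at 40 °C then loads at the unhindered terminal alkene of the pentenyl arm, expels cyclopentene to put the carbene directly on C2, closes the six-membered ring onto the alkyne in the exo mode, and is taken off the alkyne terminus by the terminal alkene of the next substrate molecule, giving 21.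

2. Step 12 (addition of the dilithio reagent). Facial selectivity at the aldehyde may be poor because a lithium-bridged transition state through the oxirane oxygen competes with the Felkin–Anh one, giving mixtures at C3. The fallback sets C3 by reduction instead of by carbon–carbon bond formation; it sets out from 16 and 17 and returns at 19. Alcohol 17 is silylated (Et3SiCl, imidazole) to (2-bromoallyloxy)triethylsilane F5, which after bromine–lithium exchange (t-BuLi, Et2O, −78 °C) adds to 16 to give the C3-epimeric allylic alcohols F6. Dess–Martin oxidation converges both epimers on the epoxy enone F7. Zn(BH4)2 in Et2O at −30 °C reduces F7 through the chelate between the ketone and oxirane oxygens, hydride entering past the C4 hydrogen, to give the (3R)-alcohol F8. Pyridine-buffered HF·pyridine then removes the primary triethylsilyl group to give 19.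

3. Step 7 (CBS reduction). The oxazaborolidine may discriminate poorly between two unsaturated ketone substituents of similar effective size, and conjugate hydroboration of the ynone may compete. The fallback sets C6 in a carbon–carbon bond-forming step; it sets out from Weinreb amide 8 and returns at alcohol 12. Cp2Zr(H)Cl in THF reduces the amide chemoselectively (the tert-butyl ester is untouched) to the (Z)-enal F9. A ZnMe2/ProPhenol-catalysed addition of alkyne 9 (the enantiomer of 2,6-bis[[2-(hydroxydiphenylmethyl)pyrrolidin-1-yl]methyl]-4-methylphenol that delivers the S carbinol; toluene, 4 °C) then forms the C6–C1 bond and the C6 stereocentre together, giving 12.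

**Further compounds**

F1 | step 14 | ethyl (Z)-2-bromoocta-2,7-dienoate | CCOC(=O)/C(Br)=C/CCCC=C
F2 | step 14 | (Z)-2-bromoocta-2,7-dien-1-ol | OC/C(Br)=C/CCCC=C
F3 | step 14 | relay epoxy diol: analogue of 19 in which the CH2= terminus of the C2 alkene carries a pent-4-enyl arm | C=CCCC/C=C(/CO)[C@@H](O)[C@H]1O[C@@]1(C/C=C(\C)C(=O)OC(C)(C)C)[C@@H](C#C[Si](C)(C)C)O[Si](C)(C)C(C)(C)C
F4 | step 14 | relay enyne: F3 with terminal alkyne | C=CCCC/C=C(/CO)[C@@H](O)[C@H]1O[C@@]1(C/C=C(\C)C(=O)OC(C)(C)C)[C@@H](C#C)O[Si](C)(C)C(C)(C)C
F5 | step 12 | (2-bromoallyloxy)triethylsilane | C=C(Br)CO[Si](CC)(CC)CC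
F6 | step 12 | C3-epimeric allylic alcohols, primary hydroxyl as triethylsilyl ether | C=C(CO[Si](CC)(CC)CC)C(O)[C@H]1O[C@@]1(C/C=C(\C)C(=O)OC(C)(C)C)[C@@H](C#C[Si](C)(C)C)O[Si](C)(C)C(C)(C)C
F7 | step 12 | epoxy enone (C3 ketone) | C=C(CO[Si](CC)(CC)CC)C(=O)[C@H]1O[C@@]1(C/C=C(\C)C(=O)OC(C)(C)C)[C@@H](C#C[Si](C)(C)C)O[Si](C)(C)C(C)(C)C
F8 | step 12 | (3R)-allylic alcohol, primary hydroxyl as triethylsilyl ether | C=C(CO[Si](CC)(CC)CC)[C@@H](O)[C@H]1O[C@@]1(C/C=C(\C)C(=O)OC(C)(C)C)[C@@H](C#C[Si](C)(C)C)O[Si](C)(C)C(C)(C)C
F9 | step 7 | tert-butyl (2E,5Z)-7-(tert-butyldimethylsilyloxy)-5-formyl-2-methylhepta-2,5-dienoate | CC(C)(C)[Si](C)(C)OC/C=C(\C=O)C/C=C(\C)C(=O)OC(C)(C)C
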